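(The numbers in the tables were computed on assumed constants; noise was put on by code.)

The constants are hidden, so this examination rests on a balance and on a bend in the readings.

the same everywhere: partner 0.475 M
- gamma: solid substrate 0.70 M; run made earlier
- delta: solid substrate 1.1 M; run made earlier
- flask: solid substrate 0.50 M; time 15 d

| run | time / d | solid substrate / % | single product / % |
|---|---|---|---|
| gamma | 1.25 | 88.7 | 0 |
| gamma | 2.50 | 77.8 | 1.1 |
| gamma | 4.00 | 64.0 | 2.1 |
| gamma | 8.00 | 43.4 | 3.0 |
| gamma | 15.0 | 38.0 | 2.8 |
| delta | 3.00 | 83.3 | 0.3 |
| delta | 6.00 | 68.4 | 2.6 |
| delta | 10.0 | 61.8 | 0.8 |
| delta | 12.0 | 61.2 | 0.6 |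
| delta | 15.0 | 60.0 | 1.2 |

(each reading ± 0.5 percentage points)

* solid substrate at 15 d, in percent of the solid substrate charged (only what is still solid)
* single product at 15 d, in percent of the solid substrate charged
* other mono adduct at 15 d, in percent of the solid substrate charged
* bis adduct at 15 d, in percent of the solid substrate charged

- solid substrate is a solid; its amount is given per volume of the solution
- on the list of suspects stand: starting material + partner -> single product + by-product; starting material + partner -> other mono adduct + by-product; partner + single product -> bis adduct + by-product; partner + other mono adduct -> bis adduct + by-product; solid substrate <-> starting material; partner + single product -> over-reaction product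
- at the start none of the solid substrate is in solution

*What do gamma and delta share at the end?* By 15.0 d, gamma has taken up 0.434 M of its solid and delta 0.440 M. That is 91.4 % and 92.6 % of the partner charge, while 38.0 % and 60.0 % of their solid remain.

*What does one substrate cost in partner?* Gamma's uptake falls from 0.0900 d⁻¹ to 0.0515 d⁻¹ of its charge after 4.00 d. The uptake then stands at 0.252 M, half the partner charge. I read two partners per substrate, with partner as limiting reagent.

*Other mono adduct is unread, so why not one partner each?* One each asks for an uptake equal to the partner charge before the bend, yet gamma bends at less.

*Then what is the rest of the uptake?* I take it as starting material in solution, plus a share of the mono adducts, which cost one partner each and not two. My rule, for a flask that still holds solid and stalls with partner limiting, is that uptake at the stall equals half the partner charge plus the dissolved remainder, a fixed amount read from both runs: 0.200 M.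

*And this flask?* The remainder is 39.9 % of its charge, which leaves 12.6 % solid. Bis adduct lies near 47.5 %, less what stays as mono adducts.

The forecast gives solid substrate 13 %, single product 3.5 %, other mono adduct 66 % and bis adduct 13 %, starting from this: “Both earlier runs level off at the same dissolved amount, not the same percentage”. My reckoning differs from it on bis adduct.

The flask gives solid substrate 11.9 %, single product 2.83 %, other mono adduct 4.24 % and bis adduct 42.4 %.

    starting material + partner → single product + by-product (k = 2.20 M⁻¹ h⁻¹)
    starting material + partner → other mono adduct + by-product (k = 1.80 M⁻¹ h⁻¹)
    partner + single product → bis adduct + by-product (k = 2.20 M⁻¹ h⁻¹)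
    partner + other mono adduct → bis adduct + by-product (k = 0.850 M⁻¹ h⁻¹)
    solid substrate ⇌ starting material, rate k5*(cs5 - [starting material]) while solid is left; crystals form when [starting material] > cs5 (solubility = 0.190 M, k = 0.0140 h⁻¹)
    partner + single product → over-reaction product (k = 0.150 M⁻¹ h⁻¹)

In this flask, the uptake puts the dissolved remainder at 0.203 M. At 3.50 d, starting material has a half-life of 0.23 d by passing into other mono adduct, shorter than the 2.06 d of dissolution. By 7.50 d partner stands at 0 % and starting material at 25.8 %, reaching 37.0 % by 15.0 d. With 0.28 M of partner the remainder gives 32.1 % solid left, and that neighbour holds 31.1 %.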